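Readings and results are simulated for substances that don't exist, noise included.

Test slowness first: the electrophile of the dusk run creeps late on, and a slow main step is the plainest reading of that.

| flask | electrophile | nucleophile | free base | remark | time |
|---|---|---|---|---|---|
| dusk | 0.30 M | 0.40 M | 0.060 M | run made earlier |  |
| gamma | 0.20 M | 0.400 M | 0.0900 M |  | 3.0 min |
| theta | 0.20 M | 0.400 M | 0.0600 M |  | 3.0 min |

dusk run (percent of the electrophile charged)

| time / s | electrophile / % | target / % |
|---|---|---|
| 10.0 | 57.0 | 34.3 |
| 20.0 | 42.9 | 41.5 |
| 40.0 | 31.7 | 47.4 |
| 60.0 | 28.0 | 50.9 |
| 80.0 | 24.3 | 51.4 |
| 120 | 22.5 | 52.4 |

(each reading ± 0.5 percentage points)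

- no earlier run changes the charge of free base; that part of a forecast is a guess

* part of the electrophile that has reacted at the end, gamma
* part of the electrophile that has reacted at the end, theta
* what raising the concentration of free base from its lowest to its highest value here does to the part of the electrophile that has reacted (changes below 5 percentage points count as none) (no change / it falls / it rises)

Start with the main step by itself, electrophile plus nucleophile one to one, at a rate proportional to both. In dusk the electrophile loses 43 percentage points in the first 10.0 s. By 80.0 s the product of the two concentrations stands at 10.5% of its starting value, so expect about 18 points over the next 40.0 s. The readings show 1.8 points, less than that.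

Add a second process: let each turnover set acid free, and let the acid take a further nucleophile as protonated nucleophile. Write the nucleophile balance: two are spent per turnover, so this reckoning puts the stop of dusk at 0.200 M, or 66.7% of the electrophile charged. That is less than the 77.5% reacted at 120 s.

Add the free base, which takes acid in the nucleophile's place. The stop moves to 0.230 M, or 76.7%, which matches the reading. In this reckoning for dusk the nucleophile, though charged in excess, is the limiting reagent.

Last, book the 25 points reacted but not found as target as unread product, and leave the balance as it stands.

Name the acid capacity: nucleophile plus free base charged, divided by two. It is 0.245 M in gamma and 0.230 M in theta, both above the 0.20 M of electrophile. In gamma and theta the electrophile is then the limiting reagent, and 3.0 min is longer than the dusk run. Expect both flasks near completion, with no change from the free base.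

The forecast says the same: 99% for gamma, 98% for theta, no change, since “Both runs are nearly complete, so the base has no significant effect”.

The flask gives 99.1% for gamma and 98.2% for theta, a change of 0.94 points: no change.

    electrophile + nucleophile → acid set free + target (k = 0.190 M⁻¹ s⁻¹)
    nucleophile + acid set free ⇌ protonated nucleophile, settled at all times (K = 1100 M⁻¹)
    acid set free + free base ⇌ salt of the base, settled at all times (K = 7.20 × 10⁵ M⁻¹)
    target ⇌ isomer of the product (K = 0.450, k = 0.0620 s⁻¹)
    acid set free + target → side product (k = 0.0610 M⁻¹ s⁻¹)

With the electrophile charge reckoned as reacted, gamma's capacity leaves 22.5% of the nucleophile charge free, and 23.8% stands at 3.00 min. On that nucleophile the electrophile half-life by the main step is still 0.64 min, short against 3.0 min, and 0.869% of the electrophile remains. Now take the same flask as gamma with 0.16 M of nucleophile: its capacity is 0.125 M, below the electrophile charge, which puts the stop near 62.5%. The computed flask reaches 64.1%, with 2.2% of its nucleophile left.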